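Ring A of the target contains a γ,δ-unsaturated ester, C18(=O)–C4–C5–C10=C1, and the plan rests on disconnecting C4–C5 as an Ireland–Claisen bond. This leads back to a δ-lactone (ring atoms O, C18, C4, C3, C2, C1) whose carbinol carbon C1 carries ring B as a cyclohexenyl group (C10=C5). Heating its silyl ketene acetal forms C4–C5, closes ring A, shifts the alkene to C1=C10, releases C18 as the free carboxyl group, and passes the C1 configuration on to C5 and the quaternary C4, all in one operation. The lactone is assembled from a ring-B vinyllithium, a differentiated 2-methylglutarate unit and a CBS reduction.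

Key step: step 10

**Numbering, faces and design remarks**
- Halimane numbering is used. Ring A is C1–C5 and C10; ring B is C5–C10. C17 sits on C8 and C20 on C9. The side chain is C11–C15, with C16 on C13. C18 (ester carbon) and C19 (methyl) sit on C4.
- The target is 4S,5R,8R,9S,13S. The α face is the one that carries H5, C17, C19 and C20. The β face carries C11 and C18.
- The ring-B starting material is the six-membered enone, CC1=CCCCC1=O.
- Cleaving the citronellol alkene leaves six chain carbons, whereas C11–C15 has only five. The surplus carbon is expelled as CO2 in step 3.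
- Lactone and ring A are both six-membered. O and C18 leave the ring while C10 and C5 enter it, so the ring size does not change.
- C18 travels as a methyl ester, so the borane of step 9 meets no free acid. The two carbonyl groups of the C1–C4/C18 unit are differentiated before the C1–C10 bond is made.
- An enol triflate cannot be lithiated directly. The sulfonylhydrazone gives the vinyllithium in one operation.

Assumption: C4 is carried as a mixture of epimers from the glutarate diester to the lactone and is left undefined in those SMILES, because step 10 makes this carbon planar.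

Assumption: the ligand antipode named in step 4 is the one expected to give 8R by analogy with cyclohex-2-enone. If the 2-methyl enone shows the opposite sense, the mirror-image ligand is used.

**Route**

Step 1
Reactants: 1 (S)-citronellol
Product: 2 (S)-citronellyl tert-butyldimethylsilyl ether
Conditions: TBSCl, imidazole, CH2Cl2, rt
Reagents that add atoms: tert-butyldimethylsilyl chloride, CC(C)(C)[Si](C)(C)Cl
Why: Routine silyl ether protection of the primary alcohol (C15–O), which leaves the chiral-pool centre C13 untouched and gives a group that should survive ozone, radicals, organolithiums, borane and LDA.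

Step 2
Reactants: 2 (S)-citronellyl tert-butyldimethylsilyl ether
Product: 4 (4S)-6-(tert-butyldimethylsilyloxy)-4-methylhexanoic acid, via silyloxy aldehyde 3 (not isolated)
Conditions: O3, CH2Cl2, −78 °C; Me2S, to rt; concentrate; then NaClO2, NaH2PO4, 2-methyl-2-butene, t-BuOH/H2O, rt
Reagents that add atoms: ozone, [O-][O+]=O; sodium chlorite, [Na+].[O-]Cl=O
Why: Ozonolysis of the only alkene followed by Pinnick oxidation of the crude aldehyde, both mild enough for the silyl ether and remote from C13, should give the acid whose carboxyl carbon is the one chain carbon that the target does not need.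

Step 3
Reactants: 4 (4S)-6-(tert-butyldimethylsilyloxy)-4-methylhexanoic acid
Product: 6 tert-butyl{[(3R)-5-iodo-3-methylpentyl]oxy}dimethylsilane, via acyl hypoiodite 5 (not isolated)
Conditions: PhI(OAc)2, I2, cyclohexane, W lamp, reflux
Reagents that add atoms: iodine, II
Why: Hunsdiecker-type iododecarboxylation in the hypervalent-iodine (Suárez) variant: homolysis of the acyl hypoiodite expels CO2 and the primary C11 radical is caught by iodine much faster than it can abstract hydrogen, so the chain is cut to exactly C11–C15 with C13 unchanged (its descriptor becomes R only because iodine outranks oxygen).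

Step 4
Reactants: 7 2-methylcyclohex-2-en-1-one
Product: 9 {[(3R)-2,3-dimethylcyclohex-1-en-1-yl]oxy}trimethylsilane, via aluminium enolate 8 (not isolated)
Conditions: Me3Al, CuTC (cat.), (R,S,S)-BINOL bis(1-phenylethyl)amine phosphoramidite (cat.), Et2O, −30 °C; then TMSOTf, THF, −30 to 0 °C
Reagents that add atoms: trimethylaluminium, C[Al](C)C; trimethylsilyl triflate, C[Si](C)(C)OS(=O)(=O)C(F)(F)F
Why: Copper-catalysed asymmetric conjugate addition of a methylaluminium reagent to the 2-substituted enone, in which the chiral phosphoramidite–copper complex chooses the enone face and so sets C8 (R), followed by O-silylation that stores the regiodefined C9=C10 enolate in isolable form.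

Step 5
Reactants: 9 {[(3R)-2,3-dimethylcyclohex-1-en-1-yl]oxy}trimethylsilane; 6 tert-butyl{[(3R)-5-iodo-3-methylpentyl]oxy}dimethylsilane
Product: 11 ring-B ketone (2S,3R)-2-[(3S)-5-(tert-butyldimethylsilyloxy)-3-methylpentyl]-2,3-dimethylcyclohexan-1-one, via lithium enolate 10 (not isolated)
Conditions: MeLi, THF, 0 °C to rt; then DMPU, 6, −20 °C to rt
Reagents that add atoms: none
Why: Regiospecific enolate alkylation (silyl enol ether cleavage with MeLi, then SN2 on the primary iodide): in the enolate the C17 methyl turns pseudoaxial to avoid A(1,2) strain with C20 and blocks its own face, so the chain should enter anti to it and set quaternary C9 (S) with C17 and C20 cis.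

Step 6
Reactants: 11 ring-B ketone
Product: 12 (E)-2,4,6-triisopropylbenzenesulfonylhydrazone of ketone 11
Conditions: 2,4,6-i-Pr3C6H2SO2NHNH2, THF, rt
Reagents that add atoms: 2,4,6-triisopropylbenzenesulfonyl hydrazide, CC(C)c1cc(C(C)C)c(S(=O)(=O)NN)c(C(C)C)c1
Why: Acid-free hydrazone condensation at the C10 ketone, a known reaction even for ketones next to a quaternary carbon, places the sulfonamide nitrogen on the C5 side and touches no stereocentre.

Step 7
Reactants: 13 dimethyl 2-methylpentanedioate (racemic)
Product: 14 methyl 5-[methoxy(methyl)amino]-2-methyl-5-oxopentanoate (racemic)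
Conditions: MeNHOMe·HCl (1 equiv), i-PrMgCl (2 equiv), THF, −20 °C
Reagents that add atoms: N,O-dimethylhydroxylamine hydrochloride, CNOC.Cl
Why: Ester aminolysis with the chloromagnesium amide (Weinreb amide formation): one equivalent of this bulky nucleophile at low temperature should take the unbranched C1 ester ahead of the α-branched C18 ester, and any regioisomeric amide is branched at its own α-carbon and should be left behind by the hindered nucleophile of step 8.

Step 8
Reactants: 12 trisylhydrazone; 14 methyl 5-[methoxy(methyl)amino]-2-methyl-5-oxopentanoate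
Product: 16 enone keto ester methyl 5-{(5R,6S)-6-[(3S)-5-(tert-butyldimethylsilyloxy)-3-methylpentyl]-5,6-dimethylcyclohex-1-en-1-yl}-2-methyl-5-oxopentanoate, via vinyllithium 15 (not isolated)
Conditions: n-BuLi (2 equiv), THF, −78 to 0 °C; then 14, −78 to −40 °C; aq NH4Cl
Reagents that add atoms: none
Why: Shapiro reaction followed by Weinreb ketone synthesis: the hydrazone dianion can only be formed at C5 because C9 is quaternary, loses sulfinate and N2 to give the C10 vinyllithium, and this should add to the unhindered chelating amide rather than to the branched ester, the tetrahedral chelate stopping the reaction at the ketone stage.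

Step 9
Reactants: 16 enone keto ester
Product: 18 δ-lactone (6R)-6-{(5R,6S)-6-[(3S)-5-(tert-butyldimethylsilyloxy)-3-methylpentyl]-5,6-dimethylcyclohex-1-en-1-yl}-3-methyltetrahydro-2H-pyran-2-one, via hydroxy ester 17 (not isolated)
Conditions: (S)-Me-CBS (cat.), BH3·SMe2, THF, −30 °C; MeOH; then PPTS (cat.), PhMe, 60 °C
Reagents that add atoms: none
Why: Corey–Bakshi–Shibata reduction followed by acid-catalysed lactonisation: the (S)-oxazaborolidine delivers hydride to the ketone face that keeps the bulky cyclohexenyl group away from the catalyst, the same sense that turns aryl methyl ketones into (R)-alcohols, so C1 should be set as R under reagent control, and the δ-hydroxy ester then closes with loss of methanol under conditions too mild to ionise the allylic alcohol or cleave the silyl ether.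

Step 10
Reactants: 18 δ-lactone
Product: 21 15-O-TBS-halim-1(10)-en-18-oic acid (4S,5R,8R,9S,13S), via silyl ketene acetal 19 (not isolated), via trimethylsilyl ester 20 (not isolated)
Conditions: LDA, THF, −78 °C; TMSCl/Et3N, −78 °C to rt; solvent change to PhMe, 110 °C; then H2O/THF, rt
Reagents that add atoms: none
Why: LDA removes the C4 proton of either C4 epimer and TMSCl traps the enolate on oxygen, giving a cyclic ketene acetal whose geometry (C3 cis to the ring oxygen, C19 cis to OSi) is fixed by the six-membered ring; on heating, the array C4=C18–O–C1–C10=C5 undergoes a concerted suprafacial [3,3] shift, and water then cleaves the silyl ester. The closest known reaction type is the Ireland–Claisen rearrangement of alkenyl-substituted lactones into cycloalkenecarboxylic acids, which runs through boat transition states. Ring A (C1, C2, C3, C4, C5, C10) closes because the C2–C3 tether spans the termini C1 and C4 of the pericyclic array, so a chair is out of reach and the only mode of closure is a bicyclo[2.2.2]octane-like boat. C5 is controlled by C1: ring closure demands C2 cis to C5 on the new C1=C10 bond (H1 facing C9), and with 1R the C1–O bond then stands on the β face of ring B, so C4 arrives on that same face and H5 ends α (5R). C4 is controlled by the ring-fixed ketene acetal inside the boat, where C18 lies over C10, C19 over C6 and C3 over H5, so that C18 finishes on the side of ring A that holds C6 and C19 on the side of H5 (4S). The step needs O- rather than C-silylation and bonding on one ring-B face only: the fully substituted enolate carbon secures the first, and the second is a matched case because the β face lies opposite the pseudoaxial C20 methyl on C9, while the lactone offers no second allyl system and no competing acidic site.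

Step 11
Reactants: 21 15-O-TBS-halim-1(10)-en-18-oic acid
Product: 22 methyl 15-O-TBS-halim-1(10)-en-18-oate
Conditions: MeI, K2CO3, DMF, rt
Reagents that add atoms: iodomethane, CI
Why: Carboxylate O-alkylation (SN2 on MeI) bypasses attack at the hindered C18 carbonyl and avoids acid, which could move the C1=C10 alkene into the tetrasubstituted C5=C10 position.

Step 12
Reactants: 22 methyl 15-O-TBS-halim-1(10)-en-18-oate
Product: 24 methyl 15-acetoxyhalim-1(10)-en-18-oate (target CNP0151222.1), via primary alcohol 23 (not isolated)
Conditions: TBAF, THF, rt; then Ac2O, DMAP (cat.), rt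
Reagents that add atoms: acetic anhydride, CC(=O)OC(C)=O
Why: Fluoride desilylation followed by DMAP-catalysed acetylation in the same flask, both non-acidic, should leave the hindered C18 methyl ester, the C1=C10 alkene and all five stereocentres untouched.

**Compound list**

1 | (S)-citronellol | CC(C)=CCC[C@H](C)CCO | starting material
2 | (S)-citronellyl tert-butyldimethylsilyl ether | CC(C)=CCC[C@H](C)CCO[Si](C)(C)C(C)(C)C | intermediate
3 | (4S)-6-(tert-butyldimethylsilyloxy)-4-methylhexanal (not isolated) | O=CCC[C@H](C)CCO[Si](C)(C)C(C)(C)C | intermediate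
4 | (4S)-6-(tert-butyldimethylsilyloxy)-4-methylhexanoic acid | OC(=O)CC[C@H](C)CCO[Si](C)(C)C(C)(C)C | intermediate
5 | acyl hypoiodite of acid 4 (not isolated) | IOC(=O)CC[C@H](C)CCO[Si](C)(C)C(C)(C)C | intermediate
6 | tert-butyl{[(3R)-5-iodo-3-methylpentyl]oxy}dimethylsilane | ICC[C@H](C)CCO[Si](C)(C)C(C)(C)C | intermediate
7 | 2-methylcyclohex-2-en-1-one | CC1=CCCCC1=O | starting material
8 | dimethylaluminium (3R)-2,3-dimethylcyclohex-1-en-1-olate (not isolated) | C1CC[C@@H](C)C(C)=C1O[Al](C)C | intermediate
9 | {[(3R)-2,3-dimethylcyclohex-1-en-1-yl]oxy}trimethylsilane | C1CC[C@@H](C)C(C)=C1O[Si](C)(C)C | intermediate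
10 | lithium (3R)-2,3-dimethylcyclohex-1-en-1-olate (not isolated) | C1CC[C@@H](C)C(C)=C1O[Li] | intermediate
11 | (2S,3R)-2-[(3S)-5-(tert-butyldimethylsilyloxy)-3-methylpentyl]-2,3-dimethylcyclohexan-1-one (C10 ketone, C17 and C20 cis) | O=C1CCC[C@@H](C)[C@]1(C)CC[C@H](C)CCO[Si](C)(C)C(C)(C)C | intermediate
12 | (E)-2,4,6-triisopropylbenzenesulfonylhydrazone of 11 | CC(C)c1cc(C(C)C)c(c(c1)C(C)C)S(=O)(=O)N/N=C2\CCC[C@@H](C)[C@]2(C)CC[C@H](C)CCO[Si](C)(C)C(C)(C)C | intermediate
13 | dimethyl 2-methylpentanedioate (racemic) | COC(=O)CCC(C)C(=O)OC | starting material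
14 | methyl 5-[methoxy(methyl)amino]-2-methyl-5-oxopentanoate (racemic) | COC(=O)C(C)CCC(=O)N(C)OC | intermediate
15 | C10 vinyllithium, (5R,6S)-6-[(3S)-5-(tert-butyldimethylsilyloxy)-3-methylpentyl]-5,6-dimethylcyclohex-1-en-1-yllithium (not isolated) | [Li]C1=CCC[C@@H](C)[C@]1(C)CC[C@H](C)CCO[Si](C)(C)C(C)(C)C | intermediate
16 | enone keto ester (C1 ketone, C18 methyl ester, C4 epimers) | COC(=O)C(C)CCC(=O)C1=CCC[C@@H](C)[C@]1(C)CC[C@H](C)CCO[Si](C)(C)C(C)(C)C | intermediate
17 | (1R)-hydroxy ester (C4 epimers, not isolated) | COC(=O)C(C)CC[C@@H](O)C1=CCC[C@@H](C)[C@]1(C)CC[C@H](C)CCO[Si](C)(C)C(C)(C)C | intermediate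
18 | (1R)-δ-lactone, C1 carbinol carbon, C18 lactone carbonyl, ring B as cyclohexenyl group (C4 epimers) | CC1CC[C@@H](OC1=O)C2=CCC[C@@H](C)[C@]2(C)CC[C@H](C)CCO[Si](C)(C)C(C)(C)C | intermediate
19 | cyclic trimethylsilyl ketene acetal of 18 (not isolated) | CC1=C(O[Si](C)(C)C)O[C@H](CC1)C2=CCC[C@@H](C)[C@]2(C)CC[C@H](C)CCO[Si](C)(C)C(C)(C)C | intermediate
20 | trimethylsilyl 15-O-TBS-halim-1(10)-en-18-oate (not isolated) | C[Si](C)(C)OC(=O)[C@@]1(C)CCC=C2[C@H]1CC[C@@H](C)[C@]2(C)CC[C@H](C)CCO[Si](C)(C)C(C)(C)C | intermediate
21 | 15-O-TBS-halim-1(10)-en-18-oic acid (4S,5R,8R,9S,13S) | OC(=O)[C@@]1(C)CCC=C2[C@H]1CC[C@@H](C)[C@]2(C)CC[C@H](C)CCO[Si](C)(C)C(C)(C)C | intermediate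
22 | methyl 15-O-TBS-halim-1(10)-en-18-oate | COC(=O)[C@@]1(C)CCC=C2[C@H]1CC[C@@H](C)[C@]2(C)CC[C@H](C)CCO[Si](C)(C)C(C)(C)C | intermediate
23 | methyl 15-hydroxyhalim-1(10)-en-18-oate (not isolated) | COC(=O)[C@@]1(C)CCC=C2[C@H]1CC[C@@H](C)[C@]2(C)CC[C@H](C)CCO | intermediate
24 | methyl 15-acetoxyhalim-1(10)-en-18-oate (CNP0151222.1) | COC(=O)[C@@]1(C)CCC=C2[C@H]1CC[C@@H](C)[C@]2(C)CC[C@H](C)CCOC(C)=O | target

**Totals**

Total step count: 12.
Longest linear sequence: 10 steps (1, 2, 3, 5, 6, 8, 9, 10, 11, 12).

**Steps most likely to fail**

1. Step 10 (key step).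
- What may go wrong: the boat has to press a fully substituted ketene acetal carbon against C5 beside the quaternary C9. The shift may therefore be slow enough for loss of the silyl group, C-silylation or heterolysis of the allylic C1–O bond to compete.
- Fallback, from ketone 11 back to methyl ester 22: the C4–C5 bond and ring A would be made by a cycloaddition instead of a sigmatropic shift. Ketone 11 is converted with KHMDS and PhNTf2 (THF, −78 °C) into the C10 enol triflate F1. Stille coupling with tributyl(vinyl)stannane (Pd(PPh3)4, LiCl, THF, reflux) then gives the 1-vinylcyclohexene F2. Its s-cis form is favoured, because only there does H1 rather than C2 face C9. A Diels–Alder reaction of F2 with methyl methacrylate (Me2AlCl, CH2Cl2, or heat in toluene) should join C2 to C3 and C5 to C4 ("ortho" orientation). Approach on the face opposite the C20 methyl, with the ester endo, gives the arrangement of 22. Steps 6 to 11 are then not needed.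

2. Step 5.
- What may go wrong: SN2 displacement of an unactivated primary iodide by a tetrasubstituted enolate is slow. Proton transfer, enolate equilibration towards C5, multiple alkylation and E2 elimination of the iodide may compete, and facial selectivity may erode at the higher temperature needed.
- Fallback, from silyl enol ether 9 back to ketone 11: an activated allylic electrophile is used and C13 is set afterwards. But-3-yn-1-ol is silylated (TBSCl, imidazole) to the alkyne F3. Zirconium-catalysed carboalumination (Me3Al, Cp2ZrCl2) with a paraformaldehyde quench gives the (E)-allylic alcohol F4, and Appel bromination (CBr4, PPh3) gives the allylic bromide F5. Enolate 10, released from 9 as in step 5, should be alkylated by F5 at low temperature, again anti to the C17 methyl, to give the unsaturated ketone F6. Iridium-catalysed asymmetric hydrogenation of the C12=C13 alkene (Ir–PHOX catalyst, H2, CH2Cl2, ligand antipode chosen for 13S) then gives 11. Steps 1 to 3 drop out.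

3. Step 8.
- What may go wrong: the hindered and strongly basic vinyllithium may abstract an α-proton from the amide or ester, attack the ester, or be protonated before it adds.
- Fallback, from ketone 11 back to enone 16: a weakly basic vinylchromium species and an aldehyde replace the lithium reagent and the amide. Ketone 11 is converted into enol triflate F1 as described under step 10. Amide 14 is reduced with Cp2Zr(H)Cl (THF, rt), which spares the ester, to the aldehyde ester F7. Nozaki–Hiyama–Kishi coupling of the two (CrCl2, NiCl2 cat., DMF, rt) should give the hydroxy ester F8 as a mixture at C1. Dess–Martin oxidation erases that centre and gives 16, from which step 9 sets C1 as planned.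

**Further compounds**

F1 | step 10 | (5R,6S)-6-[(3S)-5-(tert-butyldimethylsilyloxy)-3-methylpentyl]-5,6-dimethylcyclohex-1-en-1-yl triflate | FC(F)(F)S(=O)(=O)OC1=CCC[C@@H](C)[C@]1(C)CC[C@H](C)CCO[Si](C)(C)C(C)(C)C
F2 | step 10 | (5R,6S)-1-ethenyl-6-[(3S)-5-(tert-butyldimethylsilyloxy)-3-methylpentyl]-5,6-dimethylcyclohex-1-ene | C=CC1=CCC[C@@H](C)[C@]1(C)CC[C@H](C)CCO[Si](C)(C)C(C)(C)C
F3 | step 5 | (but-3-yn-1-yloxy)(tert-butyl)dimethylsilane | C#CCCO[Si](C)(C)C(C)(C)C
F4 | step 5 | (E)-5-(tert-butyldimethylsilyloxy)-3-methylpent-2-en-1-ol | OC/C=C(\C)CCO[Si](C)(C)C(C)(C)C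
F5 | step 5 | (E)-[(5-bromo-3-methylpent-3-en-1-yl)oxy](tert-butyl)dimethylsilane | BrC/C=C(\C)CCO[Si](C)(C)C(C)(C)C
F6 | step 5 | (2S,3R)-2-[(E)-5-(tert-butyldimethylsilyloxy)-3-methylpent-2-en-1-yl]-2,3-dimethylcyclohexan-1-one | O=C1CCC[C@@H](C)[C@]1(C)C/C=C(\C)CCO[Si](C)(C)C(C)(C)C
F7 | step 8 | methyl 2-methyl-5-oxopentanoate (racemic) | COC(=O)C(C)CCC=O
F8 | step 8 | hydroxy ester of the constitution of 17, mixture of C1 and C4 epimers | COC(=O)C(C)CCC(O)C1=CCC[C@@H](C)[C@]1(C)CC[C@H](C)CCO[Si](C)(C)C(C)(C)C
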